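The maple run was the neighbour I held against the alder run: the same charge, but with 0.0450 M of target in it from the start. I began with what that added target did.

| flask | starting material | coupling partner | free catalyst | target | time |
|---|---|---|---|---|---|
| alder | 0.150 M | 0.150 M | 0.00150 M |  |  |
| maple | 0.150 M | 0.150 M | 0.00150 M | 0.0450 M |  |
| cedar | 0.150 M | 0.150 M | 7.50 × 10⁻⁴ M |  |  |
| ash | 0.150 M | 0.0500 M | 0.00450 M |  | 91 min |

| run | time / min | [target] / M |
|---|---|---|
| alder run | 3.6 | 0.0026 |
| alder run | 8.1 | 0.0058 |
| alder run | 18 | 0.0132 |
| alder run | 41 | 0.0243 |
| alder run | 91 | 0.0344 |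
| maple run | 3.6 | 0.0468 |
| maple run | 8.1 | 0.0480 |
| maple run | 18 | 0.0514 |
| maple run | 41 | 0.0554 |
| maple run | 91 | 0.0555 |
| cedar run | 3.6 | 0.0016 |
| cedar run | 8.1 | 0.0027 |
| cedar run | 18 | 0.0066 |
| cedar run | 41 | 0.0124 |
| cedar run | 91 | 0.0198 |

(readings scatter by 4 × 10⁻⁴ M)

* order of the initial rate in [free catalyst], near the charge of the alder run, the rate being that where two percent of its starting material are target
* target in the ash run at 91 min, as a share of the starting material charged

- Overall: starting material + coupling partner -> target, with free catalyst as catalyst.
- Constant volume, constant temperature.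
- "The second partner" is coupling partner.
- An order is taken over about fifteen percent of the charge, up and down.

I supposed that added target leaves formation untouched. Both runs then form the same amount, and the gap between them can shrink only as target is lost. That gap fell from 0.0450 M to 0.0211 M by 91 min, which gave me 0.00832 min⁻¹: the loss constant, the share of the standing target that disappears each minute. The gap at 41 min read 0.00901 min⁻¹.

This explained where the two runs ended. Between their last readings the alder run formed 4.46 × 10⁻⁴ M min⁻¹, its slope plus its loss. The maple run, at 0.0555 M, was losing 4.62 × 10⁻⁴ M min⁻¹, about the same, so it stood flat. The alder run lost less than it formed, so it kept rising.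

I then reckoned the ash run from both ends of the alder run. Early formation was 7.88 × 10⁻⁴ M min⁻¹, so it decayed with 0.00998 min⁻¹. The cedar run, with half the catalyst, gave an order of 1.00 at 18 min. Taking formation as proportional to catalyst and coupling partner, the alder run turned over 0.00575 min⁻¹ of its partner, and I assigned the remaining 0.00423 min⁻¹ to first-order loss of partner. In the ash run, the coupling partner is the limiting reagent, capping target at 33.3%. Its 3.00 times the catalyst gives turnover of 0.0172 min⁻¹. Joining partner decay to target loss, I committed to 14.3%.

The forecast gave the same order, 1, but put the ash run higher than I did, at 27%: “Partial saturation suggests about 0.04 M, or about 27%”.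

The ash run gave 14.6%, 0.30 percentage points above my reckoning, and the order in free catalyst was 1.0, with the cedar run's rate at 0.48 of the alder run's where equal amounts had formed.

    free catalyst + starting material → loaded catalyst + by-product (87.60 L mol⁻¹ min⁻¹)
    loaded catalyst + coupling partner → target + free catalyst (3.894 L mol⁻¹ min⁻¹)
    target → decomposed product (0.008520 min⁻¹)
    coupling partner → lost reagent (0.003510 min⁻¹)

By the loss constant, the ash run's 0.0219 M of target was disappearing at 1.82 × 10⁻⁴ M min⁻¹, and the cedar run's last reading of 0.0198 M at 1.65 × 10⁻⁴ M min⁻¹.

(The readings were generated by integration with made-up constants.)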